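The readings were generated by integration with made-up constants; the scatter is artificial.

Start from the late end of the alder run, where substrate and coupling partner still make target, slowly. That slope is what to watch when you repeat these flasks: the birch run has the alder charge and is left for 10 h.

| setting | alder | ash | elm | birch |
|---|---|---|---|---|
| substrate | 0.500 M | 0.300 M | 0.500 M | 0.500 M |
| coupling partner | 1.50 M | 1.30 M | 3.00 M | 1.50 M |
| free catalyst | 0.00250 M | 0.00250 M | 0.00250 M | 0.00250 M |
| time |  |  |  | 10 h |

- alder run (time / h: [target] / M): 0.21: 0.0813; 0.36: 0.0946; 0.61: 0.1078; 1.0: 0.1295; 1.8: 0.1668; 3.0: 0.2122; 5.2: 0.2844
- ash run (time / h: [target] / M): 0.21: 0.0498; 0.36: 0.0546; 0.61: 0.0637; 1.0: 0.0706; 1.8: 0.0976; 3.0: 0.1241; 5.2: 0.1624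
- elm run (time / h: [target] / M): 0.21: 0.0991; 0.36: 0.1200; 0.61: 0.1456; 1.0: 0.1775; 1.8: 0.2433; 3.0: 0.3137; 5.2: 0.3956

(readings scatter by 0.002 M)

- Overall: substrate + coupling partner -> target, with free catalyst as catalyst.
- Constant volume, constant temperature.
- A reading of a species includes what of it is bound.
- An order is taken over about fifteen percent of the charge, up and down.

* apparent order in [coupling partner] of the starting rate, round the charge of the alder run (the rate where two percent of its substrate have turned into target)
* apparent order in [substrate] of the starting rate, round the charge of the alder run (the rate where two percent of its substrate have turned into target) (one fixed amount of target, the same in the runs compared)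
* the ash run starts with 0.200 M less of substrate and of coupling partner than the alder run, and with no target. Compared where both hold the same amount of substrate, once fifteen percent of what the ash run was charged with has turned into target, is the ash run faster, slower or alike (within a tenth)?
* target in the birch run at 10 h, as a share of the substrate charged

Take the rate first. In the alder run the mean rate up to 0.21 h is 0.387 M/h, and the target there is 32.5 times the free catalyst charged, so the catalyst is turning over. Between 0.21 h and 0.36 h the rate is 0.0887 M/h, lower by a factor of 4.36. The product [substrate][coupling partner] has fallen by a factor of 1.32 by then, which leaves roughly a factor of 3.32 for another slowing, one the readings show without naming.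

From 1.8 h on, take the rate as k[substrate][coupling partner]. Both fall one for one, so their difference stays at 1.00 M, and the ratio [coupling partner]/[substrate] grows by a factor e in each equal span, the inverse of k times that difference. The alder readings at 1.8 h and 5.2 h give 9.91 h for that span, and this ratio time is the number to carry. The ash run, with the same difference, reads 10.3 h.

From 5.2 h to 10 h the birch run has 0.484 ratio times to go, about half of one, which by my reckoning leaves 0.123 M of substrate. On the same reckoning its rate falls from 0.0264 M/h to 0.0139 M/h: a factor of 1.76 from substrate and 1.08 from coupling partner. Held at the earlier rate, the share of target at 10 h would reach 82.3 %; the accumulated slowing brings my figure down to 75.5 %.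

The forecast gave 0.35 (0.1 to 0.8) for the order in [coupling partner] and 0.9 (0.6 to 1.1) for the order in [substrate], both “rough because no reading falls inside the burst”, the ash run faster, and 76 % (71 % to 80 %) for the birch run, slightly above my figure.

The flask gives orders of 0.67 and 1.1, the ash run faster, and 75.3 % for the birch run.

    free catalyst + coupling partner ⇌ catalyst-reagent complex, settled at all times (0.3760 /M)
    catalyst-reagent complex + substrate → target + free catalyst (2416 /M/h)
    free catalyst + coupling partner → spent catalyst + coupling partner (14.22 /M/h)
    substrate + coupling partner → target (0.1001 /M/h)

The slope you watch is the direct conversion of substrate and coupling partner into target: without it the birch run holds 14.8 % at 10 h instead of 75.3 %. So the ratio time, read as 9.91 h, belongs to that conversion, and at this one temperature it shortens as the difference grows. The elm run has a difference of 2.50 M, which by this rule gives it a ratio time of 3.97 h. Counted on from its reading at 1.0 h, the reckoning puts target at half of the elm charge of substrate at 1.91 h, and the elm run reaches that point at 1.88 h.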